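**Retrosynthetic overview** (isochromene locants of the target: O2, C1, C3, C4, C4a, C5, C6, C7, C8, C8a)
- Last bond: the ester at the C7 oxygen, from (7R)-7-hydroxy-3,7-dimethyl-6H-isochromene-6,8(7H)-dione and linoleoyl chloride.
- Pyran ring (formed second): O2–C3 by 6-endo-dig addition of the formyl oxygen of a 2-formyl vinylogous acid to a propynyl group on C4a; the C8 oxygen comes from hydrolysis of a vinylogous acyl bromide.
- Carbocycle (formed first): C7–C8 and C4a–C8a in one [4+2] cycloaddition of a 2-methyl-5-propynyl-3-silyloxyfuran with 3-bromopropynal, followed in the same flask by fluoride-triggered opening of the oxygen bridge.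
- Enabling feature: O–C7(CH3)–C6(=O)–C5H=C4a is a ring-opened 2-methyl-3-oxyfuran (furan oxygen = C7–O, furan C3–O = C6=O), and C8(=O)–C8a=C1H–O2 is a masked 2-formyl ketone, i.e. an ynal dienophile. A cheap flat furan is thus dearomatised into the ring that carries the only stereocentre.
- The furan comes from a silyl-protected ethyl (S)-lactate and penta-1,3-diyne through a diynone and a furan-3(2H)-one.

Key step: step 7

Assumption: the sense of induction of the boron catalyst in step 7 is not known for this substrate pair; the enantiomer used is the one that gives 7R.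
Assumption: penta-1,3-diyne (3) and 3-bromoprop-2-ynal (12) are handled only as cold solutions and are not concentrated.

Step 1
Reactants: 1 1,4-dichlorobut-2-yne
Product: 3 penta-1,3-diyne, via sodium buta-1,3-diyn-1-ide 2 (not isolated)
Conditions: NaNH2 (3.0 equiv), liquid NH3, −40 °C; then MeI (1.0 equiv), −60 to −33 °C; NH3 evaporated, product taken up in cold THF
Reagents that add atoms: iodomethane (MeI), CI
Why: Double dehydrochlorination gives buta-1,3-diyne, the third equivalent of amide forms the monosodium acetylide, and SN2 methylation should give the diyne (acetylide alkylation in liquid ammonia).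

Step 2
Reactants: 3 penta-1,3-diyne; 4 ethyl (2S)-2-[(tert-butyldimethylsilyl)oxy]propanoate
Product: 6 (2S)-2-[(tert-butyldimethylsilyl)oxy]octa-4,6-diyn-3-one, via lithium penta-1,3-diyn-1-ide 5 (not isolated)
Conditions: n-BuLi (1.0 equiv), THF, −78 °C; then 4 (0.9 equiv), −78 °C; AcOH quench at −78 °C
Reagents that add atoms: none
Why: Acylation of a lithium acetylide by an ester, in which the tetrahedral lithium hemiketal should survive at −78 °C until the cold acidic quench, so that the ynone is not attacked a second time; the lactate stereocentre is not involved.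

Step 3
Reactants: 6 (2S)-2-[(tert-butyldimethylsilyl)oxy]octa-4,6-diyn-3-one
Product: 8 (2S)-2-methyl-5-(prop-1-yn-1-yl)furan-3(2H)-one, via hydroxy diynone 7 (not isolated)
Conditions: Bu4NF·3H2O (1.1 equiv), THF, −20 to 0 °C
Reagents that add atoms: none
Why: Fluoride removes the silyl group and the α′-alkoxide adds to the ynone β-carbon in a 5-endo-dig oxa-Michael cyclisation (the standard furan-3(2H)-one synthesis from α′-hydroxy ynones); the distal alkyne stays as the propynyl group, and the labile C2 stereocentre is of no consequence because step 4 removes it.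

Step 4
Reactants: 8 (2S)-2-methyl-5-(prop-1-yn-1-yl)furan-3(2H)-one
Product: 9 triisopropyl{[2-methyl-5-(prop-1-yn-1-yl)furan-3-yl]oxy}silane
Conditions: iPr3SiOSO2CF3 (1.2 equiv), Et3N (1.5 equiv), CH2Cl2, −78 to 0 °C
Reagents that add atoms: triisopropylsilyl trifluoromethanesulfonate, CC(C)[Si](OS(=O)(=O)C(F)(F)F)(C(C)C)C(C)C
Why: Soft enolisation and O-silylation (silyl enol ether formation driven by aromatisation) should give the electron-rich 3-silyloxyfuran and erases the lactate stereocentre.

Step 5
Reactants: 10 prop-2-yn-1-ol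
Product: 11 3-bromoprop-2-yn-1-ol
Conditions: NBS (1.1 equiv), AgNO3 (10 mol%), acetone, 23 °C
Reagents that add atoms: N-bromosuccinimide, O=C1CCC(=O)N1Br
Why: Silver-catalysed electrophilic bromination of a terminal alkyne through the silver acetylide.

Step 6
Reactants: 11 3-bromoprop-2-yn-1-ol
Product: 12 3-bromoprop-2-ynal
Conditions: 1,1,1-triacetoxy-1,1-dihydro-1,2-benziodoxol-3(1H)-one (DMP, 1.1 equiv), CH2Cl2, 0 °C; filtered cold through silica and used as a CH2Cl2 solution
Reagents that add atoms: none
Why: Dess–Martin oxidation of a primary propargylic alcohol to the ynal under non-aqueous conditions that leave the bromoalkyne untouched.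

Step 7
Reactants: 9 triisopropyl{[2-methyl-5-(prop-1-yn-1-yl)furan-3-yl]oxy}silane; 12 3-bromoprop-2-ynal
Product: 14 (3R)-2-bromo-3-hydroxy-3-methyl-4-oxo-6-(prop-1-yn-1-yl)cyclohexa-1,5-diene-1-carbaldehyde, via oxanorbornadiene cycloadduct 13 (not isolated)
Conditions: 1-(2-methylphenyl)-3,3-diphenyltetrahydro-1H,3H-pyrrolo[1,2-c][1,3,2]oxazaborole (20 mol%, whichever enantiomer leads to the 3R product), HN(SO2CF3)2 (18 mol%), CH2Cl2, −78 °C, 9 added slowly to 12 and catalyst; then Bu4NF (1.2 equiv), AcOH (1.2 equiv), THF, −78 to 0 °C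
Reagents that add atoms: none
Why: Proposed new method: the oxazaborolidinium ion binds the formyl oxygen of 12 and lowers the LUMO of its C≡C bond, and the 3-silyloxyfuran 9 (enol-ether carbon C2 most nucleophilic) adds in an asynchronous normal-demand [4+2] cycloaddition that makes C7–C8 first and C4a–C8a second; the closest known reaction types are oxazaborolidinium-catalysed Diels–Alder reactions of furan and of 2-silyloxy dienes with unsaturated carbonyl compounds, chiral boron Lewis acid-catalysed Diels–Alder reactions of acetylenic aldehydes, and thermal Diels–Alder reactions of 3-oxyfurans with 3-bromopropiolates. The carbocycle is closed by this intermolecular cycloaddition (suprafacial on diene and alkyne), which first gives the 7-oxabicyclo[2.2.1]heptadiene 13. C7 (and the transient C4a centre) is set under catalyst control: the aryl pocket of the catalyst should block one face of the bound ynal and the bulky silyloxy-bearing bridge should turn away from the boron-bound formyl group, so that one enantiotopic face of the furan reacts. Regioselectivity (furan C2 to the bromine-bearing carbon) rests on the matched polarisation of the ynal β-carbon and the enol-ether carbon, and reaction at the furan rather than at the propynyl group rests on the much higher HOMO of the oxyfuran. Fluoride then cleaves the silyl enol ether and the enolate expels the bridging oxygen from C4a (E1cB), so that the furan oxygen becomes the tertiary C7–OH and the flat furan becomes the enone ring with the quaternary stereocentre. Bromine is carried as the latent C8 oxygen and the propynyl group as the latent pyran ring.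

Step 8
Reactants: 14 (3R)-2-bromo-3-hydroxy-3-methyl-4-oxo-6-(prop-1-yn-1-yl)cyclohexa-1,5-diene-1-carbaldehyde
Product: 16 (7R)-7-hydroxy-3,7-dimethyl-6H-isochromene-6,8(7H)-dione, via vinylogous acid 15 (not isolated)
Conditions: aq. K2HPO4/KH2PO4 (pH 7.5), MeCN, 23 °C; then CuI (10 mol%), 23 °C
Reagents that add atoms: water, O
Why: Addition–elimination of water at C8 (a vinylogous acyl bromide activated by the formyl group and the dienone) should give the 2-formyl vinylogous acid, whose formyl/enol oxygen adds 6-endo-dig to the CuI-activated alkyne (a cycloisomerisation type known for 2-alkynyl formyl vinylogous acids) and closes the pyran ring without touching C7.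

Step 9
Reactants: 16 (7R)-7-hydroxy-3,7-dimethyl-6H-isochromene-6,8(7H)-dione; 17 (9Z,12Z)-octadeca-9,12-dienoyl chloride
Product: 18 (7R)-3,7-dimethyl-6,8-dioxo-7,8-dihydro-6H-isochromen-7-yl (9Z,12Z)-octadeca-9,12-dienoate
Conditions: 17 (1.3 equiv), Et3N (2.0 equiv), 4-(dimethylamino)pyridine (0.2 equiv), CH2Cl2, 0 to 23 °C
Reagents that add atoms: none
Why: Acyl transfer through the N-acylpyridinium ion should esterify the tertiary α-ketol without touching C7 or the skipped Z,Z-diene.

**Compound list**
1 | 1,4-dichlorobut-2-yne | ClCC#CCCl | starting material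
2 | sodium buta-1,3-diyn-1-ide | [Na+].[C-]#CC#C | intermediate
3 | penta-1,3-diyne | CC#CC#C | intermediate
4 | ethyl (2S)-2-[(tert-butyldimethylsilyl)oxy]propanoate | C[C@H](O[Si](C)(C)C(C)(C)C)C(=O)OCC | starting material
5 | lithium penta-1,3-diyn-1-ide | [Li+].[C-]#CC#CC | intermediate
6 | (2S)-2-[(tert-butyldimethylsilyl)oxy]octa-4,6-diyn-3-one | C[C@H](O[Si](C)(C)C(C)(C)C)C(=O)C#CC#CC | intermediate
7 | (2S)-2-hydroxyocta-4,6-diyn-3-one | C[C@H](O)C(=O)C#CC#CC | intermediate
8 | (2S)-2-methyl-5-(prop-1-yn-1-yl)furan-3(2H)-one (C2 configurationally labile) | CC#CC1=CC(=O)[C@H](C)O1 | intermediate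
9 | triisopropyl{[2-methyl-5-(prop-1-yn-1-yl)furan-3-yl]oxy}silane | CC#Cc1cc(O[Si](C(C)C)(C(C)C)C(C)C)c(C)o1 | intermediate
10 | prop-2-yn-1-ol | C#CCO | starting material
11 | 3-bromoprop-2-yn-1-ol | OCC#CBr | intermediate
12 | 3-bromoprop-2-ynal | O=CC#CBr | intermediate
13 | (1R,4R)-2-bromo-1-methyl-4-(prop-1-yn-1-yl)-6-[(triisopropylsilyl)oxy]-7-oxabicyclo[2.2.1]hepta-2,5-diene-3-carbaldehyde | C[C@@]12O[C@@](C#CC)(C=C1O[Si](C(C)C)(C(C)C)C(C)C)C(C=O)=C2Br | intermediate
14 | (3R)-2-bromo-3-hydroxy-3-methyl-4-oxo-6-(prop-1-yn-1-yl)cyclohexa-1,5-diene-1-carbaldehyde | CC#CC1=CC(=O)[C@@](C)(O)C(Br)=C1C=O | intermediate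
15 | (3S)-2,3-dihydroxy-3-methyl-4-oxo-6-(prop-1-yn-1-yl)cyclohexa-1,5-diene-1-carbaldehyde (same spatial arrangement as 14; descriptor changes by priority) | CC#CC1=CC(=O)[C@@](C)(O)C(O)=C1C=O | intermediate
16 | (7R)-7-hydroxy-3,7-dimethyl-6H-isochromene-6,8(7H)-dione | O[C@]1(C)C(=O)C=C2C=C(C)OC=C2C1=O | intermediate
17 | (9Z,12Z)-octadeca-9,12-dienoyl chloride | CCCCC/C=C\C/C=C\CCCCCCCC(=O)Cl | starting material
18 | (7R)-3,7-dimethyl-6,8-dioxo-7,8-dihydro-6H-isochromen-7-yl (9Z,12Z)-octadeca-9,12-dienoate | CCCCC/C=C\C/C=C\CCCCCCCC(=O)O[C@]1(C)C(=O)C=C2C=C(C)OC=C2C1=O | target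

Total steps: 9. Longest linear sequence: 7 steps (steps 1, 2, 3, 4, 7, 8, 9).

**Steps most likely to fail**

Step 7 (proposed method, the riskiest). The catalysed cycloaddition may fail through poor facial discrimination of the furan. The Lewis acid may also divert the silyl enol ether into addition at the formyl carbon, or the first-formed zwitterion may lose bromide before the second bond closes. The fallback uses known chemistry, sets out from 9 and 12 and returns at 16. The uncatalysed Diels–Alder reaction of 9 with 12 (CH2Cl2, −20 to 23 °C) should give racemic 2-bromo-1-methyl-4-(prop-1-yn-1-yl)-6-[(triisopropylsilyl)oxy]-7-oxabicyclo[2.2.1]hepta-2,5-diene-3-carbaldehyde F1. Bu4NF/AcOH opens it to racemic 2-bromo-3-hydroxy-3-methyl-4-oxo-6-(prop-1-yn-1-yl)cyclohexa-1,5-diene-1-carbaldehyde F2. Under the conditions of step 8 this passes through racemic 2,3-dihydroxy-3-methyl-4-oxo-6-(prop-1-yn-1-yl)cyclohexa-1,5-diene-1-carbaldehyde F3 to racemic 7-hydroxy-3,7-dimethyl-6H-isochromene-6,8(7H)-dione F4. F4 is resolved by preparative supercritical-fluid chromatography on an amylose tris(3,5-dimethylphenylcarbamate) phase, and the (7R)-enantiomer is 16.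

Step 8. Hydrolysis at C8 may be slower than self-cycloaddition or other decomposition of the free dienone 14, or the oxygen may close 5-exo instead of 6-endo. The fallback reverses the order of events, sets out from 14 and returns at 16. Au(OAc)3 (5 mol%) and CF3CO2H in 1,2-dichloroethane at 23 °C should close the pyran ring first, by 6-endo-dig attack of the formyl oxygen on the gold-activated alkyne, to give (7R)-8-bromo-7-hydroxy-3,7-dimethyl-6-oxo-6,7-dihydroisochromen-2-ium trifluoroacetate F5. Aqueous NaHCO3 then adds water at C8 of this vinylogous oxocarbenium ion, with loss of bromide, to give 16.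

Step 2. The acetylide may add a second time to the ynone that forms, and the volatile, unstable diyne may be lost or decompose before it is acylated. The fallback builds the propynyl group on the finished furan instead, sets out from 4 and returns at 9. Lithium (trimethylsilyl)acetylide (from ethynyltrimethylsilane and n-BuLi, THF, −78 °C) and 4 should give (4S)-4-[(tert-butyldimethylsilyl)oxy]-1-(trimethylsilyl)pent-1-yn-3-one F6. Bu4NF removes both silyl groups and the alkoxide cyclises to (2S)-2-methylfuran-3(2H)-one F7. iPr3SiOSO2CF3/Et3N gives triisopropyl[(2-methylfuran-3-yl)oxy]silane F8. Lithiation at the free α-position (n-BuLi, THF, −78 °C) and quenching with I2 gives [(5-iodo-2-methylfuran-3-yl)oxy]triisopropylsilane F9. Sonogashira coupling with propyne (PdCl2(PPh3)2, CuI, Et3N, THF, 23 °C) then gives 9.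

Further compounds
F1 | step 7 | racemic 2-bromo-1-methyl-4-(prop-1-yn-1-yl)-6-[(triisopropylsilyl)oxy]-7-oxabicyclo[2.2.1]hepta-2,5-diene-3-carbaldehyde | CC12OC(C#CC)(C=C1O[Si](C(C)C)(C(C)C)C(C)C)C(C=O)=C2Br
F2 | step 7 | racemic 2-bromo-3-hydroxy-3-methyl-4-oxo-6-(prop-1-yn-1-yl)cyclohexa-1,5-diene-1-carbaldehyde | CC#CC1=CC(=O)C(C)(O)C(Br)=C1C=O
F3 | step 7 | racemic 2,3-dihydroxy-3-methyl-4-oxo-6-(prop-1-yn-1-yl)cyclohexa-1,5-diene-1-carbaldehyde | CC#CC1=CC(=O)C(C)(O)C(O)=C1C=O
F4 | step 7 | racemic 7-hydroxy-3,7-dimethyl-6H-isochromene-6,8(7H)-dione | OC1(C)C(=O)C=C2C=C(C)OC=C2C1=O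
F5 | step 8 | (7R)-8-bromo-7-hydroxy-3,7-dimethyl-6-oxo-6,7-dihydroisochromen-2-ium trifluoroacetate | CC1=CC2=CC(=O)[C@@](C)(O)C(Br)=C2C=[O+]1.[O-]C(=O)C(F)(F)F
F6 | step 2 | (4S)-4-[(tert-butyldimethylsilyl)oxy]-1-(trimethylsilyl)pent-1-yn-3-one | C[C@H](O[Si](C)(C)C(C)(C)C)C(=O)C#C[Si](C)(C)C
F7 | step 2 | (2S)-2-methylfuran-3(2H)-one | C1=CC(=O)[C@H](C)O1
F8 | step 2 | triisopropyl[(2-methylfuran-3-yl)oxy]silane | Cc1occc1O[Si](C(C)C)(C(C)C)C(C)C
F9 | step 2 | [(5-iodo-2-methylfuran-3-yl)oxy]triisopropylsilane | Cc1oc(I)cc1O[Si](C(C)C)(C(C)C)C(C)C
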